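**Retrosynthetic overview**

- Target ⇐ one BCl3 step that removes the tert-butyl ester and the chelated ortho methyl ether of ring A from a protected depside.
- Protected depside ⇐ anionic (4+2) annulation with loss of CO2 that builds ring B (the pentyl benzoic acid ring). C1 (carboxyl-bearing) and C6 (pentyl-bearing) are the α- and β-carbons of tert-butyl oct-2-ynoate. C2 to C5 are the symmetric four-carbon enol chain of 3-oxoglutaric anhydride, whose central oxygen (the future C4 ester oxygen) already carries the ring A acyl group. Bonds C5–C6 and C1–C2 form.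
- Annulation partners ⇐ enol O-acylation of 3-oxoglutaric anhydride with the ring A acid chloride; heptynyllithium plus Boc2O.
- Ring A acid ⇐ divarinol: exhaustive methylation, lithiation/chlorination between the two methoxy groups (symmetric chloroarene), bromination of one of the two equivalent positions, Br/Li exchange and CO2.
- Ring order: ring A comes with divarinol; ring B is the only ring made (step 9).

Key step: step 9

Remark: the ring A ortho oxygen is carried as a methyl ether and not as an acetal, because an ortho-(alkoxymethoxy)benzoyl chloride tends to lose the acetal or close to a 1,3-benzodioxin-4-one, whereas the methyl ether survives acid chloride formation and is removed at the end by chelation-controlled BCl3 cleavage; 3-oxoglutaric anhydride is drawn as the trione and reacts through its enol.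

Step 1
Reactants: 1 5-propylbenzene-1,3-diol (divarinol)
Product: 2 1,3-dimethoxy-5-propylbenzene
Conditions: MeI (excess), K2CO3, DMF, rt
Reagents that add atoms: iodomethane, CI
Why: Williamson ether synthesis (SN2 O-methylation of both phenoxides), driven to the bis-ether with excess MeI so that no mono-ether has to be separated.

Step 2
Reactants: 2 1,3-dimethoxy-5-propylbenzene
Product: 4 2-chloro-1,3-dimethoxy-5-propylbenzene, via aryllithium 3 (not isolated)
Conditions: n-BuLi, THF, 0 °C → rt; then C2Cl6, −78 °C → rt
Reagents that add atoms: hexachloroethane, ClC(Cl)(Cl)C(Cl)(Cl)Cl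
Why: Directed ortho-metalation at the C–H flanked by both methoxy groups (the most acidic and doubly coordinated site), followed by electrophilic chlorination of the aryllithium with C2Cl6, which places chlorine unambiguously between the two oxygens.

Step 3
Reactants: 4 2-chloro-1,3-dimethoxy-5-propylbenzene
Product: 5 2-bromo-4-chloro-3,5-dimethoxy-1-propylbenzene
Conditions: NBS (1.0 equiv), MeCN, 0 °C → rt
Reagents that add atoms: N-bromosuccinimide, O=C1CCC(=O)N1Br
Why: Electrophilic aromatic bromination; the two free ring positions of symmetric 4 are equivalent (each ortho to one methoxy group and para to the other), so only one monobromide can form, and the first bromine deactivates the ring toward a second.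

Step 4
Reactants: 5 2-bromo-4-chloro-3,5-dimethoxy-1-propylbenzene
Product: 7 3-chloro-2,4-dimethoxy-6-propylbenzoic acid, via aryllithium 6 (not isolated)
Conditions: n-BuLi, THF, −78 °C; CO2 (g), −78 °C → rt; aq. HCl
Reagents that add atoms: carbon dioxide, O=C=O
Why: Bromine–lithium exchange, far faster at −78 °C than chlorine exchange or deprotonation, gives an aryllithium that is meta to chlorine (no aryne pathway) and is carboxylated by CO2.

Step 5
Reactants: 7 3-chloro-2,4-dimethoxy-6-propylbenzoic acid
Product: 8 3-chloro-2,4-dimethoxy-6-propylbenzoyl chloride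
Conditions: (COCl)2, cat. DMF, CH2Cl2, 0 °C → rt; evaporation, used crude
Reagents that add atoms: oxalyl chloride, O=C(Cl)C(=O)Cl
Why: Acid chloride formation through the Vilsmeier-type chloroiminium catalyst; the two methyl ethers and the aryl chloride are inert to the HCl released.

Step 6
Reactants: 9 3-oxopentanedioic acid
Product: 10 3-oxoglutaric anhydride (2H-pyran-2,4,6(3H,5H)-trione)
Conditions: Ac2O, AcOH, 10 °C; product filtered off
Reagents that add atoms: none
Why: Cyclodehydration of a 1,5-diacid to the six-membered cyclic anhydride through a mixed acetic anhydride, kept cold so that the product precipitates before C-acetylation or decarboxylation can set in.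

Step 7
Reactants: 10 3-oxoglutaric anhydride; 8 3-chloro-2,4-dimethoxy-6-propylbenzoyl chloride
Product: 12 2,6-dioxo-3,6-dihydro-2H-pyran-4-yl 3-chloro-2,4-dimethoxy-6-propylbenzoate, via triethylammonium enolate 11 (not isolated)
Conditions: Et3N (1.0 equiv), CH2Cl2, −20 → 0 °C; filtration under N2, no aqueous work-up, used promptly
Reagents that add atoms: none
Why: Enol ester formation by O-acylation of a cyclic β-dicarbonyl enolate with an acid chloride, in which the strongly acidic enol of 10 is deprotonated by exactly one equivalent of Et3N and the hindered, acylium-like aroyl chloride reacts at the enolate oxygen because no nucleophilic catalyst (DMAP, cyanide) is present to move the acyl group to carbon.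

Step 8
Reactants: 13 1-heptyne; 14 di-tert-butyl dicarbonate
Product: 16 tert-butyl oct-2-ynoate, via lithium heptynide 15 (not isolated)
Conditions: n-BuLi, THF, −78 °C; then 14, −78 → 0 °C; cold 1 M HCl
Reagents that add atoms: none
Why: Alkoxycarbonylation of a lithium acetylide with Boc2O (nucleophilic acyl substitution with loss of tert-butyl carbonate), a standard entry to tert-butyl alk-2-ynoates.

Step 9
Reactants: 12 2,6-dioxo-3,6-dihydro-2H-pyran-4-yl 3-chloro-2,4-dimethoxy-6-propylbenzoate; 16 tert-butyl oct-2-ynoate
Product: 19 tert-butyl 4-[(3-chloro-2,4-dimethoxy-6-propylbenzoyl)oxy]-2-hydroxy-6-pentylbenzoate, via sodium oxidopyrone 17 (not isolated), via bridged lactone alkoxide 18 (not isolated)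
Conditions: NaH (1.05 equiv), THF, 0 °C; then 16 (1.3 equiv), 0 °C → rt; cold 1 M HCl
Reagents that add atoms: none
Why: Proposed new method: NaH removes a methylene proton of 12 to give the symmetric 4-acyloxy-6-oxido-2-pyrone 17, whose carbon next to a carbonyl adds in Michael fashion to the pentyl-bearing β-carbon of ynoate 16 (ring B bond C5–C6); the allenolate α-carbon then attacks the opposite anhydride carbonyl in a 6-exo-trig Dieckmann-type closure (ring B bond C1–C2) to give bridged lactone alkoxide 18, which opens, loses CO2 and tautomerises to the chelated salicylate phenoxide. The closest known reaction type is the Tamura annulation of homophthalic and glutaconic anhydride anions with acetylenic esters; what is new is the enol-ester (acyloxy) substituent on the anhydride. Ring B is the only ring closed, formally by a (4+2) annulation with extrusion of CO2, and no stereocentre remains in the product. Three selectivities are needed: the ynoate orientation, set by conjugate-addition polarity so that the ester carbon ends next to the new phenol; closure on the anhydride carbonyl and not on the aroyl carbonyl, secured by the two ortho substituents of ring A and the higher electrophilicity of the anhydride; and retention of the aroyl group on oxygen, for which the same hindrance should suppress transfer to carbon or to the product phenoxide. Because 17 is symmetric, either of its two α-carbons leads to the same product.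

Step 10
Reactants: 19 tert-butyl 4-[(3-chloro-2,4-dimethoxy-6-propylbenzoyl)oxy]-2-hydroxy-6-pentylbenzoate
Product: 20 4-[(3-chloro-2-hydroxy-4-methoxy-6-propylbenzoyl)oxy]-2-hydroxy-6-pentylbenzoic acid (CNP0329756.0)
Conditions: BCl3 (4 equiv), CH2Cl2, −78 → 0 °C; then H2O
Reagents that add atoms: none
Why: Lewis-acid dealkylation in which BCl3 cleaves the tert-butyl ester and, through a six-membered chelate with the depside carbonyl, only the doubly flanked ortho methyl ether of ring A, while the non-chelated para methyl ether, the aryl chloride and the hindered aryl ester should stay intact at or below 0 °C.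

**Compound list**

1 | 5-propylbenzene-1,3-diol (divarinol) | CCCc1cc(O)cc(O)c1 | starting material
2 | 1,3-dimethoxy-5-propylbenzene | CCCc1cc(OC)cc(OC)c1 | intermediate
3 | (2,6-dimethoxy-4-propylphenyl)lithium | CCCc1cc(OC)c([Li])c(OC)c1 | intermediate
4 | 2-chloro-1,3-dimethoxy-5-propylbenzene | CCCc1cc(OC)c(Cl)c(OC)c1 | intermediate
5 | 2-bromo-4-chloro-3,5-dimethoxy-1-propylbenzene | CCCc1cc(OC)c(Cl)c(OC)c1Br | intermediate
6 | (3-chloro-2,4-dimethoxy-6-propylphenyl)lithium | CCCc1cc(OC)c(Cl)c(OC)c1[Li] | intermediate
7 | 3-chloro-2,4-dimethoxy-6-propylbenzoic acid | CCCc1cc(OC)c(Cl)c(OC)c1C(=O)O | intermediate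
8 | 3-chloro-2,4-dimethoxy-6-propylbenzoyl chloride | CCCc1cc(OC)c(Cl)c(OC)c1C(=O)Cl | intermediate
9 | 3-oxopentanedioic acid | O=C(CC(=O)O)CC(=O)O | starting material
10 | 3-oxoglutaric anhydride (2H-pyran-2,4,6(3H,5H)-trione) | O=C1CC(=O)OC(=O)C1 | intermediate
11 | triethylammonium 2,6-dioxo-3,6-dihydro-2H-pyran-4-olate | [O-]C1=CC(=O)OC(=O)C1.CC[NH+](CC)CC | intermediate
12 | 2,6-dioxo-3,6-dihydro-2H-pyran-4-yl 3-chloro-2,4-dimethoxy-6-propylbenzoate | CCCc1cc(OC)c(Cl)c(OC)c1C(=O)OC1=CC(=O)OC(=O)C1 | intermediate
13 | 1-heptyne | CCCCCC#C | starting material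
14 | di-tert-butyl dicarbonate | CC(C)(C)OC(=O)OC(=O)OC(C)(C)C | starting material
15 | hept-1-yn-1-yllithium | CCCCCC#C[Li] | intermediate
16 | tert-butyl oct-2-ynoate | CCCCCC#CC(=O)OC(C)(C)C | intermediate
17 | sodium 4-[(3-chloro-2,4-dimethoxy-6-propylbenzoyl)oxy]-6-oxo-6H-pyran-2-olate | CCCc1cc(OC)c(Cl)c(OC)c1C(=O)OC1=CC(=O)OC([O-])=C1.[Na+] | intermediate
18 | sodium 6-(tert-butoxycarbonyl)-8-[(3-chloro-2,4-dimethoxy-6-propylbenzoyl)oxy]-3-oxo-5-pentyl-2-oxabicyclo[2.2.2]octa-5,7-dien-1-olate (racemic, transient) | CCCCCC1=C(C(=O)OC(C)(C)C)C2([O-])C=C(OC(=O)c3c(CCC)cc(OC)c(Cl)c3OC)C1C(=O)O2.[Na+] | intermediate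
19 | tert-butyl 4-[(3-chloro-2,4-dimethoxy-6-propylbenzoyl)oxy]-2-hydroxy-6-pentylbenzoate | CCCCCc1cc(OC(=O)c2c(CCC)cc(OC)c(Cl)c2OC)cc(O)c1C(=O)OC(C)(C)C | intermediate
20 | 4-[(3-chloro-2-hydroxy-4-methoxy-6-propylbenzoyl)oxy]-2-hydroxy-6-pentylbenzoic acid | CCCCCc1cc(OC(=O)c2c(CCC)cc(OC)c(Cl)c2O)cc(O)c1C(=O)O | target

**Step count**

Total: 10 steps. Longest linear sequence: 8 steps (1, 2, 3, 4, 5, 7, 9, 10).

**Steps most likely to fail**

1. Step 9 (annulation, proposed new method). Conjugate addition to a β-alkyl ynoate may be slow enough for the oxidopyrone to condense with itself, the aroyl group may migrate from oxygen to carbon or to the new phenoxide, or the allenolate may be protonated before ring closure. Fallback by known chemistry, setting out from acid chloride 8 and returning at 19: commercially available 2,4-dihydroxy-6-pentylbenzoic acid (olivetolic acid, CCCCCc1cc(O)cc(O)c1C(=O)O) is esterified with tert-butyl 2,2,2-trichloroacetimidate (CH2Cl2/cyclohexane, rt, no acid catalyst) to tert-butyl 2,4-dihydroxy-6-pentylbenzoate F1. Its free para hydroxyl (the ortho hydroxyl is hydrogen-bonded to the ester) is then acylated by 8 (Et3N, CH2Cl2) in a classical depside esterification to give 19.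

2. Step 7 (enol O-acylation of the anhydride). The amine may open or self-condense the sensitive anhydride, acylation may go to carbon or occur twice, and the product may hydrolyse during handling. Fallback setting out from 8 and returning at 12: commercially available di-tert-butyl 3-oxopentanedioate is O-acylated by 8 (Et3N, CH2Cl2, 0 °C) to di-tert-butyl 3-[(3-chloro-2,4-dimethoxy-6-propylbenzoyl)oxy]pent-2-enedioate F2. CF3CO2H in CH2Cl2 removes both tert-butyl groups to give 3-[(3-chloro-2,4-dimethoxy-6-propylbenzoyl)oxy]pent-2-enedioic acid F3. Ac2O at rt then closes the cyclic anhydride 12; the mobile glutaconic double bond lets either geometry cyclise.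

3. Step 10 (global dealkylation). The para methyl ether may be lost together with the ortho one, or the depside link may be cleaved while the Lewis acid is bound. Fallback setting out from acid 7 and returning at 20, which moves the chelation-controlled demethylation to a robust early intermediate and ends with hydrogenolysis:
 - BCl3 (CH2Cl2, −78 → 0 °C) on 7 gives 3-chloro-2-hydroxy-4-methoxy-6-propylbenzoic acid F4.
 - BnBr, K2CO3, DMF gives benzyl 2-(benzyloxy)-3-chloro-4-methoxy-6-propylbenzoate F5.
 - KOH, DMSO/H2O, 80 °C gives 2-(benzyloxy)-3-chloro-4-methoxy-6-propylbenzoic acid F6.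
 - (COCl)2, cat. DMF gives 2-(benzyloxy)-3-chloro-4-methoxy-6-propylbenzoyl chloride F7.
 - Acylation of 10 as in step 7 gives 2,6-dioxo-3,6-dihydro-2H-pyran-4-yl 2-(benzyloxy)-3-chloro-4-methoxy-6-propylbenzoate F8.
 - Annulation with 16 as in step 9 gives tert-butyl 4-{[2-(benzyloxy)-3-chloro-4-methoxy-6-propylbenzoyl]oxy}-2-hydroxy-6-pentylbenzoate F9.
 - CF3CO2H in CH2Cl2 gives 4-{[2-(benzyloxy)-3-chloro-4-methoxy-6-propylbenzoyl]oxy}-2-hydroxy-6-pentylbenzoic acid F10.
 - Brief hydrogenolysis (H2, 1 atm, Pd/C, EtOAc) removes the benzyl ether to give 20; an aryl chloride of this kind is expected to persist under these conditions.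

**Further compounds**

F1 | step 9 | tert-butyl 2,4-dihydroxy-6-pentylbenzoate | CCCCCc1cc(O)cc(O)c1C(=O)OC(C)(C)C
F2 | step 7 | di-tert-butyl 3-[(3-chloro-2,4-dimethoxy-6-propylbenzoyl)oxy]pent-2-enedioate (double-bond geometry not fixed) | CCCc1cc(OC)c(Cl)c(OC)c1C(=O)OC(=CC(=O)OC(C)(C)C)CC(=O)OC(C)(C)C
F3 | step 7 | 3-[(3-chloro-2,4-dimethoxy-6-propylbenzoyl)oxy]pent-2-enedioic acid (double-bond geometry not fixed) | CCCc1cc(OC)c(Cl)c(OC)c1C(=O)OC(=CC(=O)O)CC(=O)O
F4 | step 10 | 3-chloro-2-hydroxy-4-methoxy-6-propylbenzoic acid | CCCc1cc(OC)c(Cl)c(O)c1C(=O)O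
F5 | step 10 | benzyl 2-(benzyloxy)-3-chloro-4-methoxy-6-propylbenzoate | CCCc1cc(OC)c(Cl)c(OCc2ccccc2)c1C(=O)OCc1ccccc1
F6 | step 10 | 2-(benzyloxy)-3-chloro-4-methoxy-6-propylbenzoic acid | CCCc1cc(OC)c(Cl)c(OCc2ccccc2)c1C(=O)O
F7 | step 10 | 2-(benzyloxy)-3-chloro-4-methoxy-6-propylbenzoyl chloride | CCCc1cc(OC)c(Cl)c(OCc2ccccc2)c1C(=O)Cl
F8 | step 10 | 2,6-dioxo-3,6-dihydro-2H-pyran-4-yl 2-(benzyloxy)-3-chloro-4-methoxy-6-propylbenzoate | CCCc1cc(OC)c(Cl)c(OCc2ccccc2)c1C(=O)OC1=CC(=O)OC(=O)C1
F9 | step 10 | tert-butyl 4-{[2-(benzyloxy)-3-chloro-4-methoxy-6-propylbenzoyl]oxy}-2-hydroxy-6-pentylbenzoate | CCCCCc1cc(OC(=O)c2c(CCC)cc(OC)c(Cl)c2OCc2ccccc2)cc(O)c1C(=O)OC(C)(C)C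
F10 | step 10 | 4-{[2-(benzyloxy)-3-chloro-4-methoxy-6-propylbenzoyl]oxy}-2-hydroxy-6-pentylbenzoic acid | CCCCCc1cc(OC(=O)c2c(CCC)cc(OC)c(Cl)c2OCc2ccccc2)cc(O)c1C(=O)O
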